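Numbering: bicyclo[5.3.0]decane (C1/C7 ring fusion, C2–C6 seven-membered ring, C8–C10 cyclopentane). The seven-membered ring is opened at C3–C4 and C6–C7 into a diene (C3=C2–C1=C7, on a cyclopentene that already holds the C10 carbinol) and a vinylcarbenoid (C4–C5–C6). The key step exploits the one-carbon branch on C4 and the adjacent pair of oxygenated C6 and methyl-bearing quaternary fusion carbon C7: a chiral dirhodium carbenoid cyclopropanates the vinyl group and the cis-divinylcyclopropane rearranges, closing the bicyclo[5.3.0]decadiene and setting C6 and C7 at once. The precursors are a silyl-protected 2-ethenyl-3-methylcyclopentenol and an (E)-acetoxyvinyl diazoacetate.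

Key step: step 12

Remarks on the chemistry
- Faces: β is the face of H-1 and of the C2, C5 and C6 oxygens in the target; α is the face of the C7 methyl and the C10 oxygen. Descriptors are CIP descriptors with the locants above.
- The C10 oxygen is carried as a triethylsilyl ether: it is more robust than a trimethylsilyl ether through ten steps, adds bulk to the α-face for steps 12 and 13, and is cleaved together with the acetonide in step 19.
- The carbinol carbon made in step 2 (later C10) keeps one spatial arrangement throughout; its descriptor changes only with CIP priorities. The same holds for C6 (R in 20 to 23, S from 24 on).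
- Assumption: 3-methyl-2-methylidenebutanal and 2-oxoethyl acetate are purchased, and the two Grignard reagents are commercial THF solutions.
- Assumption: the S enantiomer of Rh2(DOSP)4, Rh2[(S)-N-(4-dodecylbenzenesulfonyl)prolinate]4, is assigned from the accepted facial model for cyclopropanation by donor/acceptor carbenoids; the R enantiomer would lead to the C6,C7 diastereomer.

Step 1
Reactants: 1 3-methyl-2-methylidenebutanal
Product: 2 3-methyl-2-methylidenebutan-1-ol
Conditions: NaBH4, CeCl3·7H2O, MeOH, 0 °C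
Reagents that add atoms: none
Why: Luche reduction delivers hydride 1,2 to the enal carbonyl and leaves the 1,1-disubstituted alkene untouched; no stereocentre is formed.

Step 2
Reactants: 2 3-methyl-2-methylidenebutan-1-ol
Product: 3 [(2R)-2-(propan-2-yl)oxiran-2-yl]methanol
Conditions: Ti(OiPr)4 (10 mol%), (−)-diisopropyl D-tartrate (12 mol%), t-BuOOH, 4 Å MS, CH2Cl2, −20 °C
Reagents that add atoms: tert-butyl hydroperoxide, CC(C)(C)OO
Why: Sharpless asymmetric epoxidation: the titanium complex of the unnatural D-(−)-tartrate delivers oxygen to the alkene face that gives the 2R epoxy alcohol, whose quaternary carbon becomes C10, and the catalytic, sieve-dried variant limits opening of this sensitive 2,2-disubstituted epoxide.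

Step 3
Reactants: 3 [(2R)-2-(propan-2-yl)oxiran-2-yl]methanol; 4 (2-methylprop-2-en-1-yl)magnesium chloride
Product: 5 (2R)-5-methyl-2-(propan-2-yl)hex-5-ene-1,2-diol
Conditions: 4 (2.5 equiv), CuI (10 mol%), THF, −30 → 0 °C; aq. NH4Cl
Reagents that add atoms: none
Why: Copper-catalysed Grignard opening of the epoxide by SN2 attack at its unsubstituted CH2 carbon (one equivalent of 4 is consumed by the hydroxyl) adds the arm that becomes C8, C7 and the C7 methyl, and no bond at the carbinol centre is broken, so its configuration is retained.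

Step 4
Reactants: 5 (2R)-5-methyl-2-(propan-2-yl)hex-5-ene-1,2-diol
Product: 7 (2R)-2-(3-methylbut-3-en-1-yl)-2-(propan-2-yl)oxirane, via primary tosylate 6 (not isolated)
Conditions: NaH, 1-(p-toluenesulfonyl)imidazole, THF, 0 → 23 °C
Reagents that add atoms: none
Why: One-pot conversion of a 1,2-diol into an epoxide: the primary alkoxide is sulfonylated selectively and the tertiary alkoxide displaces the tosylate (intramolecular Williamson reaction, 3-exo-tet), again without breaking a bond at the stereocentre.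

Step 5
Reactants: 7 (2R)-2-(3-methylbut-3-en-1-yl)-2-(propan-2-yl)oxirane; 8 ethenylmagnesium bromide
Product: 9 (4S)-7-methyl-4-(propan-2-yl)octa-1,7-dien-4-ol
Conditions: 8 (1.5 equiv), CuI (10 mol%), THF, −30 → 0 °C; aq. NH4Cl
Reagents that add atoms: none
Why: Copper-catalysed Grignard opening of the 2,2-disubstituted epoxide at its CH2 carbon installs the allyl arm (C1 and C2 after ozonolysis) and returns the tertiary alcohol with its C–O bond and configuration intact.

Step 6
Reactants: 9 (4S)-7-methyl-4-(propan-2-yl)octa-1,7-dien-4-ol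
Product: 10 triethyl{[(4S)-7-methyl-4-(propan-2-yl)octa-1,7-dien-4-yl]oxy}silane
Conditions: Et3SiOTf, 2,6-lutidine, CH2Cl2, −78 → 0 °C
Reagents that add atoms: triethylsilyl trifluoromethanesulfonate, CC[Si](CC)(CC)OS(=O)(=O)C(F)(F)F
Why: Silylation of the hindered tertiary alcohol with a silyl triflate and a hindered pyridine base caps the oxygen that would otherwise undergo O–H insertion in step 12.

Step 7
Reactants: 10 triethyl{[(4S)-7-methyl-4-(propan-2-yl)octa-1,7-dien-4-yl]oxy}silane
Product: 12 (3S)-6-oxo-3-(propan-2-yl)-3-[(triethylsilyl)oxy]heptanal, via bis-ozonide 11 (not isolated)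
Conditions: O3, CH2Cl2, −78 °C; then PPh3, −78 → 23 °C
Reagents that add atoms: ozone, [O-][O+]=O
Why: Ozonolysis with reductive work-up cleaves both terminal alkenes, the allyl group to the C2 aldehyde and the 1,1-disubstituted alkene to the C7 methyl ketone, without touching the silyl ether or the stereocentre.

Step 8
Reactants: 12 (3S)-6-oxo-3-(propan-2-yl)-3-[(triethylsilyl)oxy]heptanal
Product: 13 (5R)-2-methyl-5-(propan-2-yl)-5-[(triethylsilyl)oxy]cyclopent-1-ene-1-carbaldehyde
Conditions: piperidine (20 mol%), AcOH (20 mol%), toluene, 23 → 50 °C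
Reagents that add atoms: none
Why: Amine-catalysed intramolecular aldol condensation: the enamine of the aldehyde attacks the methyl ketone (5-exo-trig, forming C1–C7) and dehydration gives the conjugated cyclopentenecarbaldehyde, the aldehyde-enamine mode being the one favoured under amine and acid catalysis over ketone enolisation.

Step 9
Reactants: 13 (5R)-2-methyl-5-(propan-2-yl)-5-[(triethylsilyl)oxy]cyclopent-1-ene-1-carbaldehyde
Product: 14 {[(1R)-2-ethenyl-3-methyl-1-(propan-2-yl)cyclopent-2-en-1-yl]oxy}(triethyl)silane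
Conditions: Ph3PCH3Br, KOtBu, THF, 0 °C
Reagents that add atoms: methyltriphenylphosphonium bromide, C[P+](c1ccccc1)(c1ccccc1)c1ccccc1.[Br-]
Why: Wittig methylenation turns the C2 aldehyde into the C2=C3 vinyl group and leaves the tetrasubstituted ring alkene and the silyl ether untouched.

Step 10
Reactants: 15 ethyl diazoacetate; 16 2-oxoethyl acetate
Product: 17 ethyl 4-(acetyloxy)-2-diazo-3-hydroxybutanoate (racemic)
Conditions: DBU (10 mol%), MeCN, 0 → 23 °C
Reagents that add atoms: none
Why: Base-catalysed aldol-type addition of the acidic C–H of the diazo ester to the aldehyde gives the β-hydroxy-α-diazo ester with the diazo group retained; the new carbinol centre is racemic and disappears in step 11.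

Step 11
Reactants: 17 ethyl 4-(acetyloxy)-2-diazo-3-hydroxybutanoate
Product: 18 ethyl (3E)-4-(acetyloxy)-2-diazobut-3-enoate
Conditions: POCl3, Et3N, CH2Cl2, 0 °C
Reagents that add atoms: none
Why: Dehydration of a β-hydroxy-α-diazo ester through its dichlorophosphate is the standard entry to vinyldiazoacetates and should give the more stable E enol acetate by loss of the C4 proton; 18 is kept cold and used at once.

Step 12
Reactants: 14 {[(1R)-2-ethenyl-3-methyl-1-(propan-2-yl)cyclopent-2-en-1-yl]oxy}(triethyl)silane; 18 ethyl (3E)-4-(acetyloxy)-2-diazobut-3-enoate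
Product: 20 ethyl (6R,7S,10R)-6-(acetyloxy)-7-methyl-10-(propan-2-yl)-10-[(triethylsilyl)oxy]bicyclo[5.3.0]deca-1,4-diene-4-carboxylate, via cis-divinylcyclopropane 19 (not isolated)
Conditions: Rh2(S-DOSP)4 (2 mol%), hexane, −40 → 23 °C, 18 (1.5 equiv) added over 2 h; then toluene, 100 °C
Reagents that add atoms: none
Why: Proposed new method: Rh2(S-DOSP)4 converts 18 into a donor/acceptor vinylcarbenoid whose carbenoid carbon (C4) adds across the monosubstituted C2=C3 alkene of 14, bonding first to the terminal C3, to give the cis-divinylcyclopropane 19, and on heating 19 undergoes a [3,3]-sigmatropic (Cope) shift through the boat transition state in which the C2–C4 bond breaks and C6–C7 forms. The closest known reaction type is the dirhodium prolinate-catalysed tandem cyclopropanation and Cope rearrangement of vinyldiazoacetates with 1,3-dienes; an acyloxy group on the vinyl terminus of the carbenoid and a fully substituted ring carbon as rearrangement terminus go beyond it. The seven-membered ring is closed by this sigmatropic C6–C7 bond formation, driven by release of cyclopropane strain, so that the two events together amount to a [4+3] annulation onto the cyclopentene. C6 and C7 arise together: the boat places the E-acetoxy group and C8 on one side and H-6 and the C7 methyl on the other, so the E geometry of 18 fixes the C6/C7 relationship, and their absolute sense follows from the face of cyclopropanation, which the chiral catalyst dictates (the S catalyst is the one predicted for the 1R,2S cyclopropane) with C10, three atoms from the first bond formed, as a bystander. The step needs the carbenoid to choose the vinyl group over the tetrasubstituted ring alkene, the allylic C–H bonds and oxygen, which the preference of these carbenoids for monosubstituted alkenes and the silyl cap on the C10 oxygen should secure, and it needs the vinyl group to end cis to the cyclopentenyl group, the normal outcome for donor/acceptor carbenoids. Because the C7 methyl points into the boat, the rearrangement is expected to require the heating period and not to run at the temperature of the cyclopropanation.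

Step 13
Reactants: 20 ethyl (6R,7S,10R)-6-(acetyloxy)-7-methyl-10-(propan-2-yl)-10-[(triethylsilyl)oxy]bicyclo[5.3.0]deca-1,4-diene-4-carboxylate
Product: 22 ethyl (1S,2S,6R,7S,10R)-6-(acetyloxy)-2-hydroxy-7-methyl-10-(propan-2-yl)-10-[(triethylsilyl)oxy]bicyclo[5.3.0]dec-4-ene-4-carboxylate, via alkylborane 21 (not isolated)
Conditions: BH3·THF (1.3 equiv), THF, 0 °C; then NaBO3·4H2O, H2O, 23 °C
Reagents that add atoms: sodium perborate (used as the tetrahydrate), [Na+].[Na+].O[B-]1(O)OO[B-](O)(O)OO1
Why: Hydroboration–oxidation: borane adds syn and anti-Markovnikov to the electron-rich C1=C2 alkene (the ester-conjugated alkene is deactivated), boron to C2 and hydrogen to C1 from the β-face opposite the angular C7 methyl and the C10 silyloxy group, as in the hydroboration of steroidal 5-enes anti to the angular methyl, and perborate oxidation with retention gives the 2β-alcohol and the trans ring fusion without hydrolysing the acetate.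

Step 14
Reactants: 22 ethyl (1S,2S,6R,7S,10R)-6-(acetyloxy)-2-hydroxy-7-methyl-10-(propan-2-yl)-10-[(triethylsilyl)oxy]bicyclo[5.3.0]dec-4-ene-4-carboxylate
Product: 23 (1S,2S,6R,7S,10R)-4-(hydroxymethyl)-7-methyl-10-(propan-2-yl)-10-[(triethylsilyl)oxy]bicyclo[5.3.0]dec-4-ene-2,6-diol
Conditions: iBu2AlH (6 equiv), CH2Cl2, −78 → 0 °C; aq. potassium sodium tartrate
Reagents that add atoms: none
Why: Reduction with diisobutylaluminium hydride converts the conjugated ester into the primary allylic alcohol by 1,2-reduction and cleaves the acetate in the same operation, leaving the silyl ether and all stereocentres unchanged.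

Step 15
Reactants: 23 (1S,2S,6R,7S,10R)-4-(hydroxymethyl)-7-methyl-10-(propan-2-yl)-10-[(triethylsilyl)oxy]bicyclo[5.3.0]dec-4-ene-2,6-diol
Product: 24 (1S,2S,4S,5S,6S,7S,10R)-4,5-epoxy-4-(hydroxymethyl)-7-methyl-10-(propan-2-yl)-10-[(triethylsilyl)oxy]bicyclo[5.3.0]decane-2,6-diol
Conditions: VO(acac)2 (5 mol%), t-BuOOH, CH2Cl2, 0 → 23 °C
Reagents that add atoms: tert-butyl hydroperoxide, CC(C)(C)OO
Why: Vanadium-catalysed hydroxyl-directed epoxidation: the allylic C6 hydroxyl, helped by the homoallylic C2 hydroxyl on the same face, delivers oxygen syn to the β-face of C4=C5, which sets C4 and C5.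

Step 16
Reactants: 24 (1S,2S,4S,5S,6S,7S,10R)-4,5-epoxy-4-(hydroxymethyl)-7-methyl-10-(propan-2-yl)-10-[(triethylsilyl)oxy]bicyclo[5.3.0]decane-2,6-diol
Product: 26 (1S,2S,5R,6S,7S,10R)-7-methyl-4-methylidene-10-(propan-2-yl)-10-[(triethylsilyl)oxy]bicyclo[5.3.0]decane-2,5,6-triol, via epoxy iodide 25 (not isolated)
Conditions: I2, PPh3, imidazole, THF, 0 °C; then Zn dust, AcOH, 23 °C
Reagents that add atoms: none
Why: Appel iodination is selective for the primary hydroxyl, and zinc then brings about reductive β-elimination of the 2,3-epoxy iodide (epoxide to allylic alcohol transposition), which breaks the C4–O bond, forms the C4 methylidene and leaves the C5–O bond with its β configuration.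

Step 17
Reactants: 26 (1S,2S,5R,6S,7S,10R)-7-methyl-4-methylidene-10-(propan-2-yl)-10-[(triethylsilyl)oxy]bicyclo[5.3.0]decane-2,5,6-triol
Product: 27 (1S,2S,5R,6S,7S,10R)-5,6-(isopropylidenedioxy)-7-methyl-4-methylidene-10-(propan-2-yl)-10-[(triethylsilyl)oxy]bicyclo[5.3.0]decan-2-ol
Conditions: Me2C(OMe)2, PPTS (cat.), CH2Cl2, 23 °C
Reagents that add atoms: 2,2-dimethoxypropane, COC(C)(C)OC
Why: Acid-catalysed transacetalisation forms the five-membered isopropylidene acetal only on the cis-vicinal C5/C6 diol and leaves the isolated C2 hydroxyl free.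

Step 18
Reactants: 27 (1S,2S,5R,6S,7S,10R)-5,6-(isopropylidenedioxy)-7-methyl-4-methylidene-10-(propan-2-yl)-10-[(triethylsilyl)oxy]bicyclo[5.3.0]decan-2-ol; 28 3-methylbutanoyl chloride
Product: 29 (1S,2S,5R,6S,7S,10R)-5,6-(isopropylidenedioxy)-7-methyl-4-methylidene-10-(propan-2-yl)-10-[(triethylsilyl)oxy]bicyclo[5.3.0]decan-2-yl 3-methylbutanoate
Conditions: pyridine, DMAP (cat.), CH2Cl2, 0 → 23 °C
Reagents that add atoms: none
Why: DMAP-catalysed acylation of the only free hydroxyl, the secondary C2 alcohol, proceeds with retention because the C2–O bond is not broken.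

Step 19
Reactants: 29 (1S,2S,5R,6S,7S,10R)-5,6-(isopropylidenedioxy)-7-methyl-4-methylidene-10-(propan-2-yl)-10-[(triethylsilyl)oxy]bicyclo[5.3.0]decan-2-yl 3-methylbutanoate
Product: 30 (1S,2S,5R,6S,7S,10R)-5,6,10-trihydroxy-7-methyl-4-methylidene-10-(propan-2-yl)bicyclo[5.3.0]decan-2-yl 3-methylbutanoate
Conditions: 1 M aq. HCl, THF, 23 °C
Reagents that add atoms: none
Why: Mild aqueous acid hydrolyses the acetonide and cleaves the tertiary triethylsilyl ether in one operation (acetal hydrolysis and protodesilylation), conditions under which the ester and the allylic diol should persist, to give the target.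

Compound list
1 | 3-methyl-2-methylidenebutanal | C=C(C=O)C(C)C | starting material
2 | 3-methyl-2-methylidenebutan-1-ol | C=C(CO)C(C)C | intermediate
3 | [(2R)-2-(propan-2-yl)oxiran-2-yl]methanol | OC[C@]1(C(C)C)CO1 | intermediate
4 | (2-methylprop-2-en-1-yl)magnesium chloride | CC(=C)C[Mg]Cl | starting material
5 | (2R)-5-methyl-2-(propan-2-yl)hex-5-ene-1,2-diol | OC[C@](O)(C(C)C)CCC(C)=C | intermediate
6 | (2R)-2-hydroxy-5-methyl-2-(propan-2-yl)hex-5-en-1-yl 4-methylbenzenesulfonate (not isolated) | Cc1ccc(cc1)S(=O)(=O)OC[C@](O)(C(C)C)CCC(C)=C | intermediate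
7 | (2R)-2-(3-methylbut-3-en-1-yl)-2-(propan-2-yl)oxirane | CC(=C)CC[C@@]1(C(C)C)CO1 | intermediate
8 | ethenylmagnesium bromide | C=C[Mg]Br | starting material
9 | (4S)-7-methyl-4-(propan-2-yl)octa-1,7-dien-4-ol | C=CC[C@](O)(C(C)C)CCC(C)=C | intermediate
10 | triethyl{[(4S)-7-methyl-4-(propan-2-yl)octa-1,7-dien-4-yl]oxy}silane | C=CC[C@](O[Si](CC)(CC)CC)(C(C)C)CCC(C)=C | intermediate
11 | bis-ozonide of 10: both alkenes as 1,2,4-trioxolanes, carbinol carbon unchanged, ozonide carbons unassigned (not isolated) | O1COOC1C[C@](O[Si](CC)(CC)CC)(C(C)C)CCC1(C)OOCO1 | intermediate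
12 | (3S)-6-oxo-3-(propan-2-yl)-3-[(triethylsilyl)oxy]heptanal | O=CC[C@](O[Si](CC)(CC)CC)(C(C)C)CCC(C)=O | intermediate
13 | (5R)-2-methyl-5-(propan-2-yl)-5-[(triethylsilyl)oxy]cyclopent-1-ene-1-carbaldehyde | O=CC1=C(C)CC[C@@]1(O[Si](CC)(CC)CC)C(C)C | intermediate
14 | {[(1R)-2-ethenyl-3-methyl-1-(propan-2-yl)cyclopent-2-en-1-yl]oxy}(triethyl)silane | C=CC1=C(C)CC[C@@]1(O[Si](CC)(CC)CC)C(C)C | intermediate
15 | ethyl diazoacetate | CCOC(=O)C=[N+]=[N-] | starting material
16 | 2-oxoethyl acetate | CC(=O)OCC=O | starting material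
17 | ethyl 4-(acetyloxy)-2-diazo-3-hydroxybutanoate (racemic) | CCOC(=O)C(=[N+]=[N-])C(O)COC(C)=O | intermediate
18 | ethyl (3E)-4-(acetyloxy)-2-diazobut-3-enoate | CCOC(=O)C(=[N+]=[N-])/C=C/OC(C)=O | intermediate
19 | ethyl (1R,2S)-1-[(E)-2-(acetyloxy)ethenyl]-2-{(5R)-2-methyl-5-(propan-2-yl)-5-[(triethylsilyl)oxy]cyclopent-1-en-1-yl}cyclopropane-1-carboxylate (not isolated) | CCOC(=O)[C@]1(/C=C/OC(C)=O)C[C@H]1C2=C(C)CC[C@@]2(O[Si](CC)(CC)CC)C(C)C | intermediate
20 | ethyl (6R,7S,10R)-6-(acetyloxy)-7-methyl-10-(propan-2-yl)-10-[(triethylsilyl)oxy]bicyclo[5.3.0]deca-1,4-diene-4-carboxylate | C1=C(C(=O)OCC)CC=C2[C@](C)(CC[C@@]2(O[Si](CC)(CC)CC)C(C)C)[C@@H]1OC(C)=O | intermediate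
21 | ethyl (1R,2S,6R,7S,10R)-6-(acetyloxy)-2-boranyl-7-methyl-10-(propan-2-yl)-10-[(triethylsilyl)oxy]bicyclo[5.3.0]dec-4-ene-4-carboxylate, the C2 monoalkylborane (not isolated) | C1=C(C(=O)OCC)C[C@H](B)[C@@H]2[C@](C)(CC[C@@]2(O[Si](CC)(CC)CC)C(C)C)[C@@H]1OC(C)=O | intermediate
22 | ethyl (1S,2S,6R,7S,10R)-6-(acetyloxy)-2-hydroxy-7-methyl-10-(propan-2-yl)-10-[(triethylsilyl)oxy]bicyclo[5.3.0]dec-4-ene-4-carboxylate | C1=C(C(=O)OCC)C[C@H](O)[C@@H]2[C@](C)(CC[C@@]2(O[Si](CC)(CC)CC)C(C)C)[C@@H]1OC(C)=O | intermediate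
23 | (1S,2S,6R,7S,10R)-4-(hydroxymethyl)-7-methyl-10-(propan-2-yl)-10-[(triethylsilyl)oxy]bicyclo[5.3.0]dec-4-ene-2,6-diol | C1=C(CO)C[C@H](O)[C@@H]2[C@](C)(CC[C@@]2(O[Si](CC)(CC)CC)C(C)C)[C@@H]1O | intermediate
24 | (1S,2S,4S,5S,6S,7S,10R)-4,5-epoxy-4-(hydroxymethyl)-7-methyl-10-(propan-2-yl)-10-[(triethylsilyl)oxy]bicyclo[5.3.0]decane-2,6-diol | OC[C@@]12C[C@H](O)[C@@H]3[C@](C)(CC[C@@]3(O[Si](CC)(CC)CC)C(C)C)[C@H](O)[C@@H]1O2 | intermediate
25 | (1S,2S,4R,5S,6S,7S,10R)-4,5-epoxy-4-(iodomethyl)-7-methyl-10-(propan-2-yl)-10-[(triethylsilyl)oxy]bicyclo[5.3.0]decane-2,6-diol (not isolated) | IC[C@@]12C[C@H](O)[C@@H]3[C@](C)(CC[C@@]3(O[Si](CC)(CC)CC)C(C)C)[C@H](O)[C@@H]1O2 | intermediate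
26 | (1S,2S,5R,6S,7S,10R)-7-methyl-4-methylidene-10-(propan-2-yl)-10-[(triethylsilyl)oxy]bicyclo[5.3.0]decane-2,5,6-triol | C=C1C[C@H](O)[C@@H]2[C@](C)(CC[C@@]2(O[Si](CC)(CC)CC)C(C)C)[C@H](O)[C@@H]1O | intermediate
27 | (1S,2S,5R,6S,7S,10R)-5,6-(isopropylidenedioxy)-7-methyl-4-methylidene-10-(propan-2-yl)-10-[(triethylsilyl)oxy]bicyclo[5.3.0]decan-2-ol | C=C1C[C@H](O)[C@@H]2[C@](C)(CC[C@@]2(O[Si](CC)(CC)CC)C(C)C)[C@@H]3OC(C)(C)O[C@H]13 | intermediate
28 | 3-methylbutanoyl chloride | CC(C)CC(Cl)=O | starting material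
29 | (1S,2S,5R,6S,7S,10R)-5,6-(isopropylidenedioxy)-7-methyl-4-methylidene-10-(propan-2-yl)-10-[(triethylsilyl)oxy]bicyclo[5.3.0]decan-2-yl 3-methylbutanoate | C=C1C[C@H](OC(=O)CC(C)C)[C@@H]2[C@](C)(CC[C@@]2(O[Si](CC)(CC)CC)C(C)C)[C@@H]3OC(C)(C)O[C@H]13 | intermediate
30 | (1S,2S,5R,6S,7S,10R)-5,6,10-trihydroxy-7-methyl-4-methylidene-10-(propan-2-yl)bicyclo[5.3.0]decan-2-yl 3-methylbutanoate | C=C1C[C@H](OC(=O)CC(C)C)[C@@H]2[C@](C)(CC[C@@]2(O)C(C)C)[C@H](O)[C@@H]1O | target

Total step count: 19 steps.
Longest linear sequence: 17 steps (steps 1 to 9, then 12 to 19); steps 10 and 11 form the second arm.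

Steps most likely to fail

Step 12. What may go wrong: the acetoxy-substituted carbenoid is lost to dimerisation, to cyclisation to a pyrazole or to attack at its vinylogous position; the rearrangement stalls, or leaks through epimerisation of the cyclopropane, because the C7 methyl points into the boat; or the catalyst and the C10 centre are mismatched. Fallback (known reactions only; it sets out from 13 and comes back at 20): the C6–C7 bond is made by a [2,3]-Wittig rearrangement and the ring is closed by olefin metathesis.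
- Luche reduction of 13 (NaBH4, CeCl3·7H2O, MeOH) gives [(5R)-2-methyl-5-(propan-2-yl)-5-[(triethylsilyl)oxy]cyclopent-1-en-1-yl]methanol F1.
- NaH and allyl bromide give the bis-allylic ether triethyl{[(1R)-3-methyl-1-(propan-2-yl)-2-[(prop-2-en-1-yloxy)methyl]cyclopent-2-en-1-yl]oxy}silane F2.
- n-BuLi in THF at −78 °C removes a proton from the unsubstituted allyl group. The [2,3]-shift onto the ring alkene forms C6–C7 and moves the alkene out of the ring, giving (1R)-1-[(1S,3R)-1-methyl-2-methylidene-3-(propan-2-yl)-3-[(triethylsilyl)oxy]cyclopentyl]prop-2-en-1-ol F3. The methyl group cis to the migration terminus should favour the C6/C7 relationship of 20; the face with respect to C10 is less certain and may call for a separation.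
- Acetylation (Ac2O, pyridine, DMAP) gives (1R)-1-[(1S,3R)-1-methyl-2-methylidene-3-(propan-2-yl)-3-[(triethylsilyl)oxy]cyclopentyl]prop-2-en-1-yl acetate F4.
- OsO4 (cat.) and NaIO4 with 2,6-lutidine cleave the vinyl group to the aldehyde (1S)-1-[(1S,3R)-1-methyl-2-methylidene-3-(propan-2-yl)-3-[(triethylsilyl)oxy]cyclopentyl]-2-oxoethyl acetate F5. The methylidene, flanked by two quaternary carbons, should react more slowly.
- Horner–Wadsworth–Emmons reaction (LiCl, iPr2NEt, MeCN, chosen to spare the epimerisable C6) with ethyl 2-(diethoxyphosphoryl)pent-4-enoate F6 (made from triethyl phosphonoacetate, NaH and allyl bromide) gives ethyl (2E,4R)-4-(acetyloxy)-4-[(1S,3R)-1-methyl-2-methylidene-3-(propan-2-yl)-3-[(triethylsilyl)oxy]cyclopentyl]-2-(prop-2-en-1-yl)but-2-enoate F7.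
- Ring-closing metathesis of the allyl group with the methylidene (second-generation Grubbs catalyst, toluene, 80 °C) forms C1=C2 and gives 20.

Step 13. What may go wrong: borane adds from the α-face, on the side of the angular methyl, which gives the cis ring fusion and the 2α-alcohol, or it reduces the conjugated ester. Fallback (it sets out from 20 and comes back at 24): the hydrogen at C1 and the oxygen at C2 are delivered from the β-oriented C6 oxygen through a silicon tether.
- iBu2AlH reduces 20 to (6R,7S,10R)-4-(hydroxymethyl)-7-methyl-10-(propan-2-yl)-10-[(triethylsilyl)oxy]bicyclo[5.3.0]deca-1,4-dien-6-ol F8.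
- VO(acac)2 and t-BuOOH epoxidise only the allylic C4=C5 alkene, syn to the C6 hydroxyl, giving (4S,5S,6S,7S,10R)-4,5-epoxy-4-(hydroxymethyl)-7-methyl-10-(propan-2-yl)-10-[(triethylsilyl)oxy]bicyclo[5.3.0]dec-1-en-6-ol F9.
- (HMe2Si)2NH converts both hydroxyls into dimethylsilyl ethers, giving the bis(dimethylsilyl) ether of F9 F10.
- Pt2[(CH2=CHSiMe2)2O]3 in toluene at 60 °C brings about intramolecular hydrosilylation of C1=C2 from the C6–O–SiHMe2 group. The addition must be syn and β, and silicon should go to C2 because C1 lies between two quaternary carbons; this gives the 2-C,6-O-dimethylsilylene-bridged oxasilinane F11.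
- Tamao–Fleming oxidation (H2O2, KF, KHCO3, THF/MeOH) replaces silicon by hydroxyl with retention, frees the other two hydroxyls and gives 24.

Step 8. What may go wrong: loss of the β-silyloxy group from the enamine or iminium ion (elimination to an enal), or ring closure in the other sense (ketone enolate onto the aldehyde). Fallback (it sets out from 5 and comes back at 14): the ring is closed by enyne metathesis, with no carbonyl β to the silyloxy group.
- Parikh–Doering oxidation of the primary hydroxyl of 5 (SO3·pyridine, DMSO, iPr2NEt) gives (2R)-2-hydroxy-5-methyl-2-(propan-2-yl)hex-5-enal F12.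
- The Ohira–Bestmann reagent (dimethyl (1-diazo-2-oxopropyl)phosphonate, K2CO3, MeOH) gives (3R)-6-methyl-3-(propan-2-yl)hept-6-en-1-yn-3-ol F13.
- Et3SiOTf and 2,6-lutidine give triethyl{[(3R)-6-methyl-3-(propan-2-yl)hept-6-en-1-yn-3-yl]oxy}silane F14.
- Ring-closing enyne metathesis (second-generation Grubbs catalyst, ethylene, toluene, 80 °C) joins the inner alkyne carbon (C1) to C7, passes the alkene CH2 to the alkyne terminus as C3 and gives 14. Closure in the endo sense to a six-membered diene is the risk of this variant.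

Further compounds
F1 | step 12 | [(5R)-2-methyl-5-(propan-2-yl)-5-[(triethylsilyl)oxy]cyclopent-1-en-1-yl]methanol | OCC1=C(C)CC[C@@]1(O[Si](CC)(CC)CC)C(C)C
F2 | step 12 | triethyl{[(1R)-3-methyl-1-(propan-2-yl)-2-[(prop-2-en-1-yloxy)methyl]cyclopent-2-en-1-yl]oxy}silane | C=CCOCC1=C(C)CC[C@@]1(O[Si](CC)(CC)CC)C(C)C
F3 | step 12 | (1R)-1-[(1S,3R)-1-methyl-2-methylidene-3-(propan-2-yl)-3-[(triethylsilyl)oxy]cyclopentyl]prop-2-en-1-ol | C=C1[C@](C)(CC[C@@]1(O[Si](CC)(CC)CC)C(C)C)[C@H](O)C=C
F4 | step 12 | (1R)-1-[(1S,3R)-1-methyl-2-methylidene-3-(propan-2-yl)-3-[(triethylsilyl)oxy]cyclopentyl]prop-2-en-1-yl acetate | C=C1[C@](C)(CC[C@@]1(O[Si](CC)(CC)CC)C(C)C)[C@H](OC(C)=O)C=C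
F5 | step 12 | (1S)-1-[(1S,3R)-1-methyl-2-methylidene-3-(propan-2-yl)-3-[(triethylsilyl)oxy]cyclopentyl]-2-oxoethyl acetate | C=C1[C@](C)(CC[C@@]1(O[Si](CC)(CC)CC)C(C)C)[C@H](OC(C)=O)C=O
F6 | step 12 | ethyl 2-(diethoxyphosphoryl)pent-4-enoate | CCOC(=O)C(CC=C)P(=O)(OCC)OCC
F7 | step 12 | ethyl (2E,4R)-4-(acetyloxy)-4-[(1S,3R)-1-methyl-2-methylidene-3-(propan-2-yl)-3-[(triethylsilyl)oxy]cyclopentyl]-2-(prop-2-en-1-yl)but-2-enoate | C=C1[C@](C)(CC[C@@]1(O[Si](CC)(CC)CC)C(C)C)[C@H](OC(C)=O)/C=C(\CC=C)C(=O)OCC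
F8 | step 13 | (6R,7S,10R)-4-(hydroxymethyl)-7-methyl-10-(propan-2-yl)-10-[(triethylsilyl)oxy]bicyclo[5.3.0]deca-1,4-dien-6-ol | C1=C(CO)CC=C2[C@](C)(CC[C@@]2(O[Si](CC)(CC)CC)C(C)C)[C@@H]1O
F9 | step 13 | (4S,5S,6S,7S,10R)-4,5-epoxy-4-(hydroxymethyl)-7-methyl-10-(propan-2-yl)-10-[(triethylsilyl)oxy]bicyclo[5.3.0]dec-1-en-6-ol | OC[C@@]12CC=C3[C@](C)(CC[C@@]3(O[Si](CC)(CC)CC)C(C)C)[C@H](O)[C@@H]1O2
F10 | step 13 | bis(dimethylsilyl) ether of F9 (C6 oxygen and hydroxymethyl oxygen) | C[SiH](C)OC[C@@]12CC=C3[C@](C)(CC[C@@]3(O[Si](CC)(CC)CC)C(C)C)[C@H](O[SiH](C)C)[C@@H]1O2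
F11 | step 13 | 2-C,6-O-dimethylsilylene-bridged oxasilinane from F10 (H-1 and C2–Si on the β-face) | C[SiH](C)OC[C@@]12C[C@H]4[C@@H]3[C@](C)(CC[C@@]3(O[Si](CC)(CC)CC)C(C)C)[C@H](O[Si]4(C)C)[C@@H]1O2
F12 | step 8 | (2R)-2-hydroxy-5-methyl-2-(propan-2-yl)hex-5-enal | O=C[C@](O)(C(C)C)CCC(C)=C
F13 | step 8 | (3R)-6-methyl-3-(propan-2-yl)hept-6-en-1-yn-3-ol | C#C[C@](O)(C(C)C)CCC(C)=C
F14 | step 8 | triethyl{[(3R)-6-methyl-3-(propan-2-yl)hept-6-en-1-yn-3-yl]oxy}silane | C#C[C@](O[Si](CC)(CC)CC)(C(C)C)CCC(C)=C
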